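**Retrosynthetic overview**

1. Target ⇒ one acyclic precursor, (1E,3Z,6S)-6-bromo-7-(bromomethyl)-1-chloro-3-methylocta-1,3,7-triene. A single chloronium-triggered cation–olefin cyclisation makes the only ring (bond between the quaternary C5 and the C6 methylene of the target) and, through a bromonium relay closed by chloride, also the C1–Cl bond; all three new stereocentres follow from the one C–Br centre.
2. Dibromotriene ⇒ (3R)-2-methylidene-1,3-diol by double deoxybromination (inversion at the secondary carbinol).
3. Diol ⇒ 2-(silylmethyl) allylic alcohol by Sharpless epoxidation and Peterson-type epoxide opening (sets the one stereocentre carried into the key step).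
4. Allylic alcohol ⇒ propargyl alcohol + Me3SiCH2MgCl + (1E,3Z)-chlorodienyl bromide; the bromide comes from commercial (Z)-3-methylpent-2-en-4-yn-1-ol.
5. Ring order: no ring until the last step; the cyclohexane is formed once, last.

Assumption: the presumed biosynthesis is a chloronium-induced cyclisation of a halogenated ocimene-type triene (Cl+ at C4, ring bond C3–C8), with Br and Cl then added across the exocyclic methylene; locants in the explanations are those of the compound named.

**Route**

Step 1
Reactants: 1 (2Z)-3-methylpent-2-en-4-yn-1-ol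
Product: 3 (2Z,4E)-5-chloro-3-methylpenta-2,4-dien-1-ol, via alkenylzirconocene 2 (not isolated)
Conditions: Cp2Zr(H)Cl (2.2 equiv), THF, rt; then NCS, 0 °C
Reagents that add atoms: N-chlorosuccinimide, O=C1CCC(=O)N1Cl
Why: Schwartz hydrozirconation adds Zr–H syn and anti-Markovnikov to the terminal alkyne (first equivalent is consumed by the OH), and chlorination of the C–Zr bond with retention gives the (E)-chlorovinyl group while the (Z)-trisubstituted alkene is untouched (hydrozirconation–halogenation).

Step 2
Reactants: 3 (2Z,4E)-5-chloro-3-methylpenta-2,4-dien-1-ol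
Product: 4 (1E,3Z)-5-bromo-1-chloro-3-methylpenta-1,3-diene
Conditions: CBr4, PPh3, CH2Cl2, −20 °C; used crude
Reagents that add atoms: carbon tetrabromide, BrC(Br)(Br)Br
Why: Appel bromination is a neutral SN2 displacement at the primary dienylic carbon, so neither alkene geometry is disturbed.

Step 3
Reactants: 5 prop-2-yn-1-ol; 4 (1E,3Z)-5-bromo-1-chloro-3-methylpenta-1,3-diene
Product: 7 (2E,5Z,7E)-8-chloro-6-methyl-2-[(trimethylsilyl)methyl]octa-2,5,7-trien-1-ol (CH2OH cis to the C4 methylene), via alkenylmagnesium chelate 6 (not isolated)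
Conditions: 5, Me3SiCH2MgCl (2.3 equiv), CuI (10 mol %), Et2O–THF, 0 °C to reflux; then 4 (0.8 equiv), Li2CuCl4 (5 mol %), −30 to 0 °C
Reagents that add atoms: (trimethylsilyl)methylmagnesium chloride, C[Si](C)(C)C[Mg]Cl
Why: Copper-catalysed anti-carbomagnesiation of the propargylic alcohol (Duboudin–Jousseaume) puts CH2SiMe3 on C2 and gives the O-chelated alkenylmagnesium with Mg cis to CH2O, and Kochi-type Li2CuCl4 coupling at the primary carbon of 4 proceeds with retention in both partners, so the dienyl chain ends cis to CH2OH.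

Step 4
Reactants: 7 (2E,5Z,7E)-8-chloro-6-methyl-2-[(trimethylsilyl)methyl]octa-2,5,7-trien-1-ol
Product: 9 (3R,5Z,7E)-8-chloro-6-methyl-2-methylideneocta-5,7-diene-1,3-diol, via epoxysilane 8 (not isolated)
Conditions: Ti(OiPr)4 (10 mol %), L-(+)-DET (12 mol %), t-BuOOH, 4 Å MS, CH2Cl2, −20 °C; then Bu4NF, THF, 0 °C
Reagents that add atoms: tert-butyl hydroperoxide, CC(C)(C)OO
Why: Katsuki–Sharpless epoxidation touches only the allylic-alcohol alkene, and for this geometry (chain cis to CH2OH) L-(+)-DET gives the (2S,3R)-epoxide; fluoride then triggers a Peterson-type opening of the (silylmethyl)oxirane that breaks only the C2–O bond, fixing the alkene where silicon was and keeping the C3–O bond as the (3R)-carbinol.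

Step 5
Reactants: 9 (3R,5Z,7E)-8-chloro-6-methyl-2-methylideneocta-5,7-diene-1,3-diol
Product: 10 (1E,3Z,6S)-6-bromo-7-(bromomethyl)-1-chloro-3-methylocta-1,3,7-triene
Conditions: Me2C=C(Br)NMe2 (2.4 equiv), CH2Cl2, −40 to 0 °C, dark; cold silica plug, used at once
Reagents that add atoms: 1-bromo-N,N,2-trimethylprop-1-en-1-amine, CC(C)=C(Br)N(C)C
Why: Ghosez-type α-bromoenamine deoxybromination converts each OH through an alkoxyiminium bromide ion pair that collapses by SN2 under neutral conditions, so the secondary allylic carbinol is inverted (3R-OH to 6S-Br) with little allylic transposition and no excess bromide is left to racemise the product.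

Step 6
Reactants: 10 (1E,3Z,6S)-6-bromo-7-(bromomethyl)-1-chloro-3-methylocta-1,3,7-triene
Product: 11 (1S,2S,4R,5R)-2-bromo-1-(bromomethyl)-1,4-dichloro-5-[(E)-2-chloroethenyl]-5-methylcyclohexane
Conditions: Et2SCl·SbCl6 (1.1 equiv), EtNO2–CH2Cl2, −78 to −40 °C; aq. NaHCO3/Na2SO3
Reagents that add atoms: chlorodiethylsulfonium hexachloroantimonate, CC[S+](Cl)CC.Cl[Sb-](Cl)(Cl)(Cl)(Cl)Cl
Why: Proposed new method: Cl+ adds to C4 of the 1-chloro-1,3-diene of 10 (the 1,1-disubstituted alkene is deactivated by its two allylic C–Br bonds, and chloride capture of the allyl cation is reversible under SbCl5), the chlorovinyl-stabilised allyl cation is attacked at C3 by the terminal CH2 (C8) through a chair transition state in which the new C4–Cl is equatorial and anti to the new C3–C8 bond, the chlorovinyl group is axial because the 3Z geometry is carried over, and the C6–Br bond is equatorial (in the plane of the attacking alkene, so its σ* does not drain the π-nucleophile); the developing C7 cation is bridged from the equatorial side by the CH2Br bromine and the bromonium is opened axially at the tertiary carbon by chloride from SbCl6−, so all three new stereocentres follow from the (6S) C–Br centre; closest known chemistry is halonium-induced cation–olefin (polyene) cyclisation with halosulfonium hexahaloantimonate reagents together with Markovnikov anti-opening by chloride of the bromonium ion of a methylenecyclohexane (BrCl addition).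

**Compound list**

1 | (2Z)-3-methylpent-2-en-4-yn-1-ol | C#C/C(C)=C\CO | starting material
2 | chlorobis(cyclopentadienyl)[(1E,3Z)-5-{[chlorobis(cyclopentadienyl)zirconio]oxy}-3-methylpenta-1,3-dien-1-yl]zirconium (Cp drawn σ-bonded) | Cl[Zr](/C=C/C(C)=C\CO[Zr](Cl)(C1C=CC=C1)C1C=CC=C1)(C1C=CC=C1)C1C=CC=C1 | intermediate
3 | (2Z,4E)-5-chloro-3-methylpenta-2,4-dien-1-ol | Cl/C=C/C(C)=C\CO | intermediate
4 | (1E,3Z)-5-bromo-1-chloro-3-methylpenta-1,3-diene | Cl/C=C/C(C)=C\CBr | intermediate
5 | prop-2-yn-1-ol | C#CCO | starting material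
6 | [3-(chloromagnesiooxy)-2-[(trimethylsilyl)methyl]prop-1-en-1-yl]magnesium chloride, Mg cis to CH2O | Cl[Mg]/C=C(/C[Si](C)(C)C)CO[Mg]Cl | intermediate
7 | (2E,5Z,7E)-8-chloro-6-methyl-2-[(trimethylsilyl)methyl]octa-2,5,7-trien-1-ol | Cl/C=C/C(C)=C\C/C=C(\CO)C[Si](C)(C)C | intermediate
8 | [(2S,3R)-3-[(2Z,4E)-5-chloro-3-methylpenta-2,4-dien-1-yl]-2-[(trimethylsilyl)methyl]oxiran-2-yl]methanol | OC[C@]1(C[Si](C)(C)C)O[C@@H]1C/C=C(C)\C=C\Cl | intermediate
9 | (3R,5Z,7E)-8-chloro-6-methyl-2-methylideneocta-5,7-diene-1,3-diol | OCC(=C)[C@H](O)C/C=C(C)\C=C\Cl | intermediate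
10 | (1E,3Z,6S)-6-bromo-7-(bromomethyl)-1-chloro-3-methylocta-1,3,7-triene | BrCC(=C)[C@@H](Br)C/C=C(C)\C=C\Cl | intermediate
11 | (1S,2S,4R,5R)-2-bromo-1-(bromomethyl)-1,4-dichloro-5-[(E)-2-chloroethenyl]-5-methylcyclohexane | C[C@]1(/C=C/Cl)C[C@](Cl)(CBr)[C@@H](Br)C[C@H]1Cl | target

**Totals**

Total step count: 6. Longest linear sequence: 6 steps (1 → 3 → 4 → 7 → 9 → 10 → 11); propargyl alcohol 5 enters at step 3.

**Three steps most likely to fail**

Step 6 (the cascade). Risks:
- the doubly deactivated alkene may be too weak a terminator, leaving diene dichlorination products;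
- an open allyl cation could rotate about C3–C4 and lose the 3Z information;
- SbCl5 may ionise the allylic bromides;
- the chair preference set by the C6–Br bond may be modest.

Fallback: set out from bromide 4 and come back at target 11 by the stepwise sequence (cyclise first, add BrCl afterwards). Copper-catalysed coupling of 4 with 2-methylprop-1-enylmagnesium bromide gives (1E,3Z)-1-chloro-3,7-dimethylocta-1,3,6-triene F1. Shi epoxidation (D-fructose-derived ketone, Oxone) of the isolated trisubstituted alkene gives (3R)-3-[(2Z,4E)-5-chloro-3-methylpenta-2,4-dien-1-yl]-2,2-dimethyloxirane F2. Li2NiBr4 in THF opens it at the secondary carbon with inversion to (3S,5Z,7E)-3-bromo-8-chloro-2,6-dimethylocta-5,7-dien-2-ol F3. Burgess dehydration toward a methyl group gives (1E,3Z,6S)-6-bromo-1-chloro-3,7-dimethylocta-1,3,7-triene F4. The same chlorosulfonium reagent now meets a normal isopropenyl terminator, and the cation ends by proton loss to (1R,2R,4S)-4-bromo-2-chloro-1-[(E)-2-chloroethenyl]-1-methyl-5-methylidenecyclohexane F5. Bu4NBrCl2 then adds Br to the exocyclic CH2 and Cl axially to the ring carbon, giving 11.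

Step 5 (double deoxybromination). Risks: SN2′ attack at the terminal CH2 would give the achiral 2-alkylidene-1,3-dibromide, and any free bromide racemises the secondary allylic bromide by the same path.

Fallback: set out from epoxysilane 8 (isolated this time by leaving out the fluoride) and come back at 10, making the C–Br centre by SN2 at a non-allylic epoxide carbon before the alkene exists. Li2NiBr4 (THF, 0 °C) opens 8 at the secondary carbon with inversion to the β-hydroxysilane (2R,3S,5Z,7E)-3-bromo-8-chloro-6-methyl-2-[(trimethylsilyl)methyl]octa-5,7-diene-1,2-diol F6. Acid-promoted Peterson elimination (BF3·OEt2, −40 °C) gives (3S,5Z,7E)-3-bromo-8-chloro-6-methyl-2-methylideneocta-5,7-dien-1-ol F7. Appel bromination of the primary alcohol at −30 °C gives 10.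

Step 4 (epoxidation of the chain-cis, 2-silylmethyl allylic alcohol). Risks: this substrate class reacts more slowly and with lower ee than (E)-allylic alcohols, and the β-silyl epoxide may open in other ways on titanium.

Fallback: set out from bromide 4 and come back at diol 9 through an (E)-allylic alcohol and an epoxide-to-allylic-alcohol isomerisation. Zirconium-catalysed methylalumination of propargyl alcohol 5 (AlMe3, Cp2ZrCl2) gives dimethylaluminium (2E)-3-(dimethylalumanyl)-2-methylprop-2-en-1-olate F8. Pd(PPh3)4-catalysed allylation of F8 with 4 gives (2E,5Z,7E)-8-chloro-2,6-dimethylocta-2,5,7-trien-1-ol F9. Sharpless epoxidation with D-(−)-DET gives [(2R,3R)-3-[(2Z,4E)-5-chloro-3-methylpenta-2,4-dien-1-yl]-2-methyloxiran-2-yl]methanol F10. Cp2TiCl (from Cp2TiCl2 and Zn, THF) opens F10 at the tertiary carbon, and β-hydride elimination from the methyl group delivers 9 with the C3–O bond untouched.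

**Further compounds**

F1 | step 6 | (1E,3Z)-1-chloro-3,7-dimethylocta-1,3,6-triene | Cl/C=C/C(C)=C\CC=C(C)C
F2 | step 6 | (3R)-3-[(2Z,4E)-5-chloro-3-methylpenta-2,4-dien-1-yl]-2,2-dimethyloxirane | CC1(C)O[C@@H]1C/C=C(C)\C=C\Cl
F3 | step 6 | (3S,5Z,7E)-3-bromo-8-chloro-2,6-dimethylocta-5,7-dien-2-ol | CC(C)(O)[C@@H](Br)C/C=C(C)\C=C\Cl
F4 | step 6 | (1E,3Z,6S)-6-bromo-1-chloro-3,7-dimethylocta-1,3,7-triene | CC(=C)[C@@H](Br)C/C=C(C)\C=C\Cl
F5 | step 6 | (1R,2R,4S)-4-bromo-2-chloro-1-[(E)-2-chloroethenyl]-1-methyl-5-methylidenecyclohexane | C[C@]1(/C=C/Cl)CC(=C)[C@@H](Br)C[C@H]1Cl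
F6 | step 5 | (2R,3S,5Z,7E)-3-bromo-8-chloro-6-methyl-2-[(trimethylsilyl)methyl]octa-5,7-diene-1,2-diol | OC[C@@](O)(C[Si](C)(C)C)[C@@H](Br)C/C=C(C)\C=C\Cl
F7 | step 5 | (3S,5Z,7E)-3-bromo-8-chloro-6-methyl-2-methylideneocta-5,7-dien-1-ol | OCC(=C)[C@@H](Br)C/C=C(C)\C=C\Cl
F8 | step 4 | dimethylaluminium (2E)-3-(dimethylalumanyl)-2-methylprop-2-en-1-olate | C[Al](C)OC/C(C)=C/[Al](C)C
F9 | step 4 | (2E,5Z,7E)-8-chloro-2,6-dimethylocta-2,5,7-trien-1-ol | Cl/C=C/C(C)=C\C/C=C(\C)CO
F10 | step 4 | [(2R,3R)-3-[(2Z,4E)-5-chloro-3-methylpenta-2,4-dien-1-yl]-2-methyloxiran-2-yl]methanol | OC[C@@]1(C)O[C@@H]1C/C=C(C)\C=C\Cl
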